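Ring A is cut at C1–C6 and C2–C3. The step exploits the meta oxygen pair at C2 and C4 beside the C1 carboxyl. C1, its carboxyl carbon and C2 are a malonate, and C4 is a ketone carbonyl. One Michael–Claisen annulation of diallyl malonate with an acyclic enone therefore closes the carbocycle with all six substituents already in place. The enone holds C3–C6: a prenylated α′-methylene (C3), the carbonyl (C4), an α-prenyl group (C5) and the protected arylethyl chain on the β-carbon (C6). It arises from a symmetric diprenyl ketone by aldol condensation. Dehydrogenation, differentiation of the two phenols and one threefold deallylation complete the route.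

Key step: step 7

Remark on the chemistry: ring A is numbered C1 (carboxyl), C2 (OMe), C3 (prenyl), C4 (OH), C5 (prenyl), C6 (arylethyl) and ring B is the 4-hydroxyphenyl ring; prenyl means 3-methylbut-2-enyl; the target has no stereocentre, so every sp3 centre made on the way is carried as a mixture and later erased.

Step 1
Reactants: 1 dimethyl 3-oxopentanedioate; 2 prenyl bromide (1-bromo-3-methylbut-2-ene, two equivalents)
Product: 3 dimethyl 2,4-bis(3-methylbut-2-enyl)-3-oxopentanedioate (diastereomers and enol forms)
Conditions: NaH (2.1 equiv), THF, 0 °C; 2 (2.05 equiv), 0 °C → rt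
Reagents that add atoms: none
Why: Double C-alkylation of a bis-β-keto ester (acetoacetic ester alkylation), in which the disodium dianion offers one nucleophilic carbon on each flank and, after the first prenylation, the still unsubstituted terminus is the less hindered and more reactive one; the two new stereocentres are uncontrolled and vanish in step 2.

Step 2
Reactants: 3 dimethyl 2,4-bis(3-methylbut-2-enyl)-3-oxopentanedioate
Product: 4 2,10-dimethylundeca-2,9-dien-6-one
Conditions: LiCl, H2O, DMSO, 150 °C
Reagents that add atoms: none
Why: Twofold Krapcho dealkoxycarbonylation should strip both ester groups under neutral conditions, so the acid-sensitive trisubstituted alkenes are not exposed to acid.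

Step 3
Reactants: 5 methyl 3-(4-hydroxyphenyl)propanoate
Product: 6 methyl 3-[4-(allyloxy)phenyl]propanoate
Conditions: allyl bromide, K2CO3, acetone, reflux
Reagents that add atoms: allyl bromide, C=CCBr
Why: Williamson ether synthesis; the aryl allyl ether, unlike an aryl silyl ether, is inert to every alkoxide, enolate, hydride and carbonate used later and leaves together with the other allyl groups in step 11.

Step 4
Reactants: 6 methyl 3-[4-(allyloxy)phenyl]propanoate
Product: 7 3-[4-(allyloxy)phenyl]propanal
Conditions: i-Bu2AlH (1.05 equiv), CH2Cl2, −78 °C; aq. potassium sodium tartrate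
Reagents that add atoms: none
Why: Partial ester reduction with i-Bu2AlH, in which the tetrahedral aluminium hemiacetal persists at −78 °C until the quench, so the reduction should stop at the aldehyde.

Step 5
Reactants: 4 2,10-dimethylundeca-2,9-dien-6-one; 7 3-[4-(allyloxy)phenyl]propanal
Product: 8 10-[4-(allyloxy)phenyl]-8-hydroxy-2-methyl-7-(3-methylbut-2-enyl)dec-2-en-6-one (racemic syn/anti mixture)
Conditions: LiN(i-Pr)2 (1.05 equiv), THF, −78 °C; then 7; AcOH, −78 °C
Reagents that add atoms: none
Why: Directed aldol addition of a preformed lithium enolate; the ketone is symmetric, so only one enolate regioisomer exists, and the two new stereocentres need no control because step 6 removes both.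

Step 6
Reactants: 8 10-[4-(allyloxy)phenyl]-8-hydroxy-2-methyl-7-(3-methylbut-2-enyl)dec-2-en-6-one
Product: 10 (E)-10-[4-(allyloxy)phenyl]-2-methyl-7-(3-methylbut-2-enyl)deca-2,7-dien-6-one, via aldol mesylate 9 (not isolated)
Conditions: MsCl, Et3N, CH2Cl2, 0 °C; then DBU, rt
Reagents that add atoms: none
Why: Mesylation followed by E1cB elimination should give the conjugated trisubstituted enone, mainly as the sterically preferred E isomer (side chain anti to the acyl group), and either geometry would serve in step 7.

Step 7
Reactants: 10 (E)-10-[4-(allyloxy)phenyl]-2-methyl-7-(3-methylbut-2-enyl)deca-2,7-dien-6-one; 11 diallyl malonate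
Product: 13 allyl 6-{2-[4-(allyloxy)phenyl]ethyl}-3,5-bis(3-methylbut-2-enyl)-2,4-dioxocyclohexane-1-carboxylate (diastereomers and enol tautomers), via Michael adduct 12 (not isolated)
Conditions: NaH (1.4 equiv), 11 (1.5 equiv), THF, 0 °C; then allyl alcohol (cosolvent, THF–allyl alcohol 10:1) and 10, 65 °C; cold 1 M HCl
Reagents that add atoms: none
Why: The sodium enolate of 11 adds reversibly to the β-carbon of 10 (Michael addition, C1–C6), proton shuttling by the alcohol cosolvent gives 12 and from it a small share of the α′-enolate at C3, and this carbon acylates on one allyl ester with loss of allyloxide (Claisen condensation of the Dieckmann kind, C2–C3). The closest known reaction is the enone–malonate synthesis of 6-alkyl-2,4-dioxocyclohexanecarboxylates, the standard entry to alkylresorcylates, and enones with an α-alkyl or an α′-alkyl group are both known to take part in it. Ring A closes in the favoured 6-(enolendo)-exo-trig mode. The closing deprotonation of the new 1,3-dione is irreversible and draws the unfavourable addition to the α-substituted acceptor forward, and it also funnels any enol lactone from reversible O-acylation into the C-acylated ring. The step needs 1,4- over 1,2-addition, secured by the soft stabilised donor, and closure from C3 rather than C5, secured by ring size because the C5 enolate could only form a four-membered ring. The sp3 centres at C1, C3, C5 and C6 arise without any controlling element as an equilibrating mixture, and none is needed since step 8 erases all four.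

Step 8
Reactants: 13 allyl 6-{2-[4-(allyloxy)phenyl]ethyl}-3,5-bis(3-methylbut-2-enyl)-2,4-dioxocyclohexane-1-carboxylate
Product: 15 allyl 6-{2-[4-(allyloxy)phenyl]ethyl}-2,4-dihydroxy-3,5-bis(3-methylbut-2-enyl)benzoate, via C1 sulfilimine 14 (not isolated)
Conditions: LiN(SiMe3)2 (2.2 equiv), THF, −78 °C; PhS(Cl)=N-t-Bu (1.05 equiv), −78 → −20 °C; AcOH
Reagents that add atoms: none
Why: Mukaiyama dehydrogenation of an enolate, in which two equivalents of base remove the doubly activated protons at C3 and C1, the less stabilised C1 terminus of this tricarbonyl dianion attacks sulfur anti to the C6 side chain, the sulfilimine nitrogen of 14 takes the syn C6–H through a five-membered transition state and the C1=C6 enedione tautomerises to the arene, all without a free oxidant, divalent palladium or a quinone, each of which would cyclise an ortho-prenyl phenol.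

Step 9
Reactants: 15 allyl 6-{2-[4-(allyloxy)phenyl]ethyl}-2,4-dihydroxy-3,5-bis(3-methylbut-2-enyl)benzoate
Product: 16 allyl 4-(allyloxy)-6-{2-[4-(allyloxy)phenyl]ethyl}-2-hydroxy-3,5-bis(3-methylbut-2-enyl)benzoate
Conditions: allyl bromide (1.05 equiv), K2CO3 (1.1 equiv), acetone, rt → 40 °C
Reagents that add atoms: allyl bromide, C=CCBr
Why: Site-selective Williamson etherification; the C2 hydroxyl is tied up in a hydrogen bond to the ester carbonyl and is the less acidic one, so one equivalent of base and of a small halide should alkylate the C4 hydroxyl, as is usual for 2,4-dihydroxybenzoates.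

Step 10
Reactants: 16 allyl 4-(allyloxy)-6-{2-[4-(allyloxy)phenyl]ethyl}-2-hydroxy-3,5-bis(3-methylbut-2-enyl)benzoate
Product: 17 allyl 4-(allyloxy)-6-{2-[4-(allyloxy)phenyl]ethyl}-2-methoxy-3,5-bis(3-methylbut-2-enyl)benzoate
Conditions: MeI (excess), K2CO3, DMF, 40 °C
Reagents that add atoms: iodomethane, CI
Why: Williamson methylation of the one remaining, chelated phenol can be forced with excess MeI in a polar aprotic solvent because nothing else in 16 is nucleophilic or base-labile.

Step 11
Reactants: 17 allyl 4-(allyloxy)-6-{2-[4-(allyloxy)phenyl]ethyl}-2-methoxy-3,5-bis(3-methylbut-2-enyl)benzoate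
Product: 18 4-hydroxy-6-[2-(4-hydroxyphenyl)ethyl]-2-methoxy-3,5-bis(3-methylbut-2-enyl)benzoic acid (CNP0254933.0)
Conditions: Pd(PPh3)4 (5 mol %), morpholine (10 equiv), THF, rt → 40 °C; aq. citric acid
Reagents that add atoms: none
Why: Tsuji–Trost deallylation, in which zerovalent palladium ionises the allyl ester and both aryl allyl ethers at their unhindered allyl termini, so the crowding around the doubly ortho-substituted C1 carboxyl (which would make saponification harsh) plays no part, morpholine traps the π-allyl units irreversibly, and the C-bound prenyl groups and the methyl ether offer no leaving group.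

Compound list
1 | dimethyl 3-oxopentanedioate | COC(=O)CC(=O)CC(=O)OC | starting material
2 | prenyl bromide (1-bromo-3-methylbut-2-ene) | CC(C)=CCBr | starting material
3 | dimethyl 2,4-bis(3-methylbut-2-enyl)-3-oxopentanedioate | COC(=O)C(CC=C(C)C)C(=O)C(CC=C(C)C)C(=O)OC | intermediate
4 | 2,10-dimethylundeca-2,9-dien-6-one | CC(C)=CCCC(=O)CCC=C(C)C | intermediate
5 | methyl 3-(4-hydroxyphenyl)propanoate | COC(=O)CCc1ccc(O)cc1 | starting material
6 | methyl 3-[4-(allyloxy)phenyl]propanoate | COC(=O)CCc1ccc(OCC=C)cc1 | intermediate
7 | 3-[4-(allyloxy)phenyl]propanal | O=CCCc1ccc(OCC=C)cc1 | intermediate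
8 | 10-[4-(allyloxy)phenyl]-8-hydroxy-2-methyl-7-(3-methylbut-2-enyl)dec-2-en-6-one | CC(C)=CCCC(=O)C(CC=C(C)C)C(O)CCc1ccc(OCC=C)cc1 | intermediate
9 | C8 methanesulfonate of 8 (not isolated) | CC(C)=CCCC(=O)C(CC=C(C)C)C(CCc1ccc(OCC=C)cc1)OS(C)(=O)=O | intermediate
10 | (E)-10-[4-(allyloxy)phenyl]-2-methyl-7-(3-methylbut-2-enyl)deca-2,7-dien-6-one | CC(C)=CCCC(=O)/C(CC=C(C)C)=C/CCc1ccc(OCC=C)cc1 | intermediate
11 | diallyl malonate | C=CCOC(=O)CC(=O)OCC=C | starting material
12 | diallyl 2-{1-[4-(allyloxy)phenyl]-9-methyl-4-(3-methylbut-2-enyl)-5-oxodec-8-en-3-yl}malonate (not isolated) | C=CCOC(=O)C(C(=O)OCC=C)C(CCc1ccc(OCC=C)cc1)C(CC=C(C)C)C(=O)CCC=C(C)C | intermediate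
13 | allyl 6-{2-[4-(allyloxy)phenyl]ethyl}-3,5-bis(3-methylbut-2-enyl)-2,4-dioxocyclohexane-1-carboxylate | C=CCOC(=O)C1C(=O)C(CC=C(C)C)C(=O)C(CC=C(C)C)C1CCc1ccc(OCC=C)cc1 | intermediate
14 | allyl 1-(N-tert-butyl-S-phenylsulfinimidoyl)-6-{2-[4-(allyloxy)phenyl]ethyl}-3,5-bis(3-methylbut-2-enyl)-2,4-dioxocyclohexane-1-carboxylate (not isolated) | C=CCOC(=O)C1(S(=NC(C)(C)C)c2ccccc2)C(=O)C(CC=C(C)C)C(=O)C(CC=C(C)C)C1CCc1ccc(OCC=C)cc1 | intermediate
15 | allyl 6-{2-[4-(allyloxy)phenyl]ethyl}-2,4-dihydroxy-3,5-bis(3-methylbut-2-enyl)benzoate | C=CCOC(=O)c1c(O)c(CC=C(C)C)c(O)c(CC=C(C)C)c1CCc1ccc(OCC=C)cc1 | intermediate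
16 | allyl 4-(allyloxy)-6-{2-[4-(allyloxy)phenyl]ethyl}-2-hydroxy-3,5-bis(3-methylbut-2-enyl)benzoate | C=CCOC(=O)c1c(O)c(CC=C(C)C)c(OCC=C)c(CC=C(C)C)c1CCc1ccc(OCC=C)cc1 | intermediate
17 | allyl 4-(allyloxy)-6-{2-[4-(allyloxy)phenyl]ethyl}-2-methoxy-3,5-bis(3-methylbut-2-enyl)benzoate | C=CCOC(=O)c1c(OC)c(CC=C(C)C)c(OCC=C)c(CC=C(C)C)c1CCc1ccc(OCC=C)cc1 | intermediate
18 | 4-hydroxy-6-[2-(4-hydroxyphenyl)ethyl]-2-methoxy-3,5-bis(3-methylbut-2-enyl)benzoic acid | COc1c(CC=C(C)C)c(O)c(CC=C(C)C)c(CCc2ccc(O)cc2)c1C(=O)O | target

Total step count: 11. Longest linear sequence: 9 steps (1 → 3 → 4 → 8 → 10 → 13 → 15 → 16 → 17 → 18; the branch from 5 is equally long).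

Steps most likely to fail

Step 7. The conjugate addition to a trisubstituted, α-branched enone may remain on the side of the starting materials. Long heating with base may also let the enone drift out of conjugation or oligomerise before the ring closes. The fallback exchanges donor and acceptor. It sets out from 7 (with 11 and 4) and comes back at 13. Knoevenagel condensation of 7 with 11 (piperidine, AcOH, toluene, water separator) should give diallyl 2-{3-[4-(allyloxy)phenyl]propylidene}malonate F1. This is a doubly activated acceptor with no α-substituent in the way. The lithium enolate of 4 (LiN(i-Pr)2, THF, −78 °C) then adds to it and forges C5–C6 in place of C1–C6, which leads to the same adduct 12, now isolated. NaH in THF at 65 °C closes C2–C3 and gives 13.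

Step 8. The dianion has two nucleophilic carbons. Capture of sulfur at C3 in place of C1, followed by elimination into the prenyl chain, would erode the aromatisation, as would sluggish capture at the crowded C1. The fallback replaces enolate chemistry by hydride abstraction. It sets out from 13 and comes back at 15. TMSOTf and Et3N in CH2Cl2 at 0 °C should give allyl 6-{2-[4-(allyloxy)phenyl]ethyl}-3,5-bis(3-methylbut-2-enyl)-2,4-bis(trimethylsilyloxy)cyclohexa-1,3-diene-1-carboxylate F2, and any regioisomeric dienol ether would serve equally. DDQ (1.0 equiv) with 2,4,6-collidine in toluene at 0 °C dehydrogenates this dihydroarene to allyl 6-{2-[4-(allyloxy)phenyl]ethyl}-3,5-bis(3-methylbut-2-enyl)-2,4-bis(trimethylsilyloxy)benzoate F3. Its masked phenols cannot form the quinone methides that lead to chromenes. KF in MeOH frees both phenols and gives 15.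

Step 9. Site selectivity may be lost. Both positions ortho to the C4 hydroxyl are occupied, so alkylation there slows down. Once carbonate begins to deprotonate the chelated C2 hydroxyl, over-allylation may set in. The fallback sets out from 15 and comes back at 16. It is a Mitsunobu etherification with allyl alcohol (PPh3, DIAD, THF, 0 °C → rt) and runs without base. Only the more acidic, unchelated C4 phenol protonates the betaine and is alkylated, and a C2 phenoxide is never generated. No compound outside the list arises (entry F0).

Further compounds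
F1 | step 7 | diallyl 2-{3-[4-(allyloxy)phenyl]propylidene}malonate | C=CCOC(=O)C(=CCCc1ccc(OCC=C)cc1)C(=O)OCC=C
F2 | step 8 | allyl 6-{2-[4-(allyloxy)phenyl]ethyl}-3,5-bis(3-methylbut-2-enyl)-2,4-bis(trimethylsilyloxy)cyclohexa-1,3-diene-1-carboxylate | C=CCOC(=O)C1=C(O[Si](C)(C)C)C(CC=C(C)C)=C(O[Si](C)(C)C)C(CC=C(C)C)C1CCc1ccc(OCC=C)cc1
F3 | step 8 | allyl 6-{2-[4-(allyloxy)phenyl]ethyl}-3,5-bis(3-methylbut-2-enyl)-2,4-bis(trimethylsilyloxy)benzoate | C=CCOC(=O)c1c(O[Si](C)(C)C)c(CC=C(C)C)c(O[Si](C)(C)C)c(CC=C(C)C)c1CCc1ccc(OCC=C)cc1
F0 | step 9 | none | none
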